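**Retrosynthetic overview**

- The strategy rests on ring C. Its C3–OH/C4=O unit (a 3-hydroxy-4-pyranone) is the enol of a 2-arylchromane-3,4-dione, so C3 and C4 are two adjacent carbonyl-level carbons of like polarity, and joining them requires polarity inversion at one of them.
- Target 19 ⇐ MOM removal and acyloin oxidation ⇐ dihydroflavonol 16 ⇐ C3–C4 disconnection (carbene-catalysed intramolecular crossed benzoin) ⇐ dialdehyde 15. Rings A and B are brought in intact; ring C is the only ring formed.
- Dialdehyde 15 ⇐ reduction and twofold oxidation ⇐ ester aldehyde 13 ⇐ O1–C2 ether bond (Williamson) between phenol 6 and α-bromo arylacetate 12.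
- Phenol 6 ⇐ 2,4,6-trihydroxybenzaldehyde (twofold C-prenylation, 4-O-methylation, mono-MOM protection). Bromide 12 ⇐ 3-hydroxy-4-methoxyphenylacetic acid (esterification, MOM protection, α-bromination).

Key step: step 10

Remark: the target has no stereocentre, so the ether-bearing carbon of 12–15 and C2/C3 of 16 are carried as racemates; ring B is taken from commercial 3-hydroxy-4-methoxyphenylacetic acid, whose CH2 and CO2H carbons become C2 and C3.

**Route**

Step 1
Reactants: 1 2,4,6-trihydroxybenzaldehyde; 2 prenyl bromide (1-bromo-3-methylbut-2-ene)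
Product: 4 2,4,6-trihydroxy-3,5-bis(3-methylbut-2-enyl)benzaldehyde, via mono-C-prenylated aldehyde 3 (not isolated)
Conditions: prenyl bromide (2.1 equiv in total), 10% aq. KOH, 0 °C → rt
Reagents that add atoms: prenyl bromide (second equivalent), CC(C)=CCBr
Why: Acylphloroglucinol phenoxides are ambident and in water are alkylated at carbon; the first equivalent of prenyl bromide gives the 3-prenyl compound 3, whose phenoxide is still nucleophilic at the one remaining free ring carbon C5 and takes up the second equivalent, so twofold nuclear C-prenylation should give 4 after separation from mono- and O-prenylated material.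

Step 2
Reactants: 4 2,4,6-trihydroxy-3,5-bis(3-methylbut-2-enyl)benzaldehyde
Product: 5 2,6-dihydroxy-4-methoxy-3,5-bis(3-methylbut-2-enyl)benzaldehyde
Conditions: MeI (1.05 equiv), K2CO3 (1.0 equiv), acetone, rt
Reagents that add atoms: iodomethane, CI
Why: The 4-OH is para to the formyl group and not held in a hydrogen bond to it, so it is the most acidic phenol and one equivalent of carbonate should direct the Williamson methylation there.

Step 3
Reactants: 5 2,6-dihydroxy-4-methoxy-3,5-bis(3-methylbut-2-enyl)benzaldehyde
Product: 6 2-hydroxy-4-methoxy-6-(methoxymethoxy)-3,5-bis(3-methylbut-2-enyl)benzaldehyde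
Conditions: MOMCl (1.1 equiv), i-Pr2NEt, CH2Cl2, 0 °C → rt
Reagents that add atoms: chloromethyl methyl ether, COCCl
Why: Once one of the two equivalent ortho hydroxyls is capped, the other is locked in the hydrogen bond to the formyl oxygen and resists MOMCl/amine, so the MOM ether formation is self-limiting at the mono stage.

Step 4
Reactants: 7 3-hydroxy-4-methoxyphenylacetic acid
Product: 8 methyl 2-(3-hydroxy-4-methoxyphenyl)acetate
Conditions: MeOH, H2SO4 (cat.), reflux
Reagents that add atoms: methanol, CO
Why: Fischer esterification of an unhindered arylacetic acid in excess methanol; the phenol is untouched.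

Step 5
Reactants: 8 methyl 2-(3-hydroxy-4-methoxyphenyl)acetate
Product: 9 methyl 2-[4-methoxy-3-(methoxymethoxy)phenyl]acetate
Conditions: MOMCl, i-Pr2NEt, CH2Cl2, 0 °C → rt
Reagents that add atoms: chloromethyl methyl ether, COCCl
Why: MOM ether formation on a free, unchelated phenol, giving the same protecting group as on ring A so that one acid step removes both at the end.

Step 6
Reactants: 9 methyl 2-[4-methoxy-3-(methoxymethoxy)phenyl]acetate
Product: 12 methyl 2-bromo-2-[4-methoxy-3-(methoxymethoxy)phenyl]acetate (racemic), via lithium ester enolate 10 (not isolated), via trimethylsilyl ketene acetal 11 (not isolated)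
Conditions: LiN(SiMe3)2, THF, −78 °C; Me3SiCl; then NBS, −78 → 0 °C; used crude
Reagents that add atoms: N-bromosuccinimide, O=C1CCC(=O)N1Br
Why: α-Halogenation of an ester through its silyl ketene acetal places bromine only at the benzylic α-carbon and avoids both ring bromination of the electron-rich arene and double bromination; the new centre is racemic.

Step 7
Reactants: 6 2-hydroxy-4-methoxy-6-(methoxymethoxy)-3,5-bis(3-methylbut-2-enyl)benzaldehyde; 12 methyl 2-bromo-2-[4-methoxy-3-(methoxymethoxy)phenyl]acetate
Product: 13 methyl 2-[2-formyl-5-methoxy-3-(methoxymethoxy)-4,6-bis(3-methylbut-2-enyl)phenoxy]-2-[4-methoxy-3-(methoxymethoxy)phenyl]acetate (racemic)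
Conditions: K2CO3, DMF, rt
Reagents that add atoms: none
Why: Williamson ether synthesis in which carbonate in DMF breaks the chelate of the acidic ortho-formyl phenol and the phenoxide displaces a bromide doubly activated (benzylic and α to the ester) for SN2, forming the O1–C2 bond; room temperature keeps the ester α-proton from engaging the neighbouring formyl group.

Step 8
Reactants: 13 methyl 2-[2-formyl-5-methoxy-3-(methoxymethoxy)-4,6-bis(3-methylbut-2-enyl)phenoxy]-2-[4-methoxy-3-(methoxymethoxy)phenyl]acetate
Product: 14 2-[2-(hydroxymethyl)-5-methoxy-3-(methoxymethoxy)-4,6-bis(3-methylbut-2-enyl)phenoxy]-2-[4-methoxy-3-(methoxymethoxy)phenyl]ethanol (racemic)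
Conditions: LiAlH4, THF, 0 °C; Fieser work-up; used without chromatography
Reagents that add atoms: none
Why: Hydride reduction takes the ester and the aryl aldehyde to the two primary alcohols in one operation, while the MOM ethers, aryl ethers and prenyl alkenes are inert.

Step 9
Reactants: 14 2-[2-(hydroxymethyl)-5-methoxy-3-(methoxymethoxy)-4,6-bis(3-methylbut-2-enyl)phenoxy]-2-[4-methoxy-3-(methoxymethoxy)phenyl]ethanol
Product: 15 4-methoxy-2-(methoxymethoxy)-6-{1-[4-methoxy-3-(methoxymethoxy)phenyl]-2-oxoethoxy}-3,5-bis(3-methylbut-2-enyl)benzaldehyde (racemic)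
Conditions: Dess–Martin periodinane (2.5 equiv), NaHCO3, CH2Cl2, 0 °C → rt; used at once
Reagents that add atoms: none
Why: Dess–Martin oxidation should convert the benzylic and the aliphatic primary alcohol to aldehydes without over-oxidation, and the bicarbonate buffer spares the MOM ethers and the enolisable α-aryl aldehyde.

Step 10
Reactants: 15 4-methoxy-2-(methoxymethoxy)-6-{1-[4-methoxy-3-(methoxymethoxy)phenyl]-2-oxoethoxy}-3,5-bis(3-methylbut-2-enyl)benzaldehyde
Product: 16 trans-3-hydroxy-7-methoxy-5-(methoxymethoxy)-2-[4-methoxy-3-(methoxymethoxy)phenyl]-6,8-bis(3-methylbut-2-enyl)chroman-4-one (racemic; the 2R,3R enantiomer is drawn)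
Conditions: 3-benzyl-5-(2-hydroxyethyl)-4-methylthiazolium chloride (20 mol%), DBU (20 mol%), t-BuOH, 40 °C, Ar
Reagents that add atoms: none
Why: DBU frees the thiazol-2-ylidene, which adds to the ring A formyl group (future C4) and after proton transfer gives the hydroxy-enamine, an acyl anion equivalent that attacks the side-chain formyl carbon (future C3); proton transfer and loss of the carbene then release the α-hydroxy ketone. The closest known reaction type is the thiazolylidene-catalysed intramolecular crossed benzoin of 2-(2-oxoalkoxy)benzaldehydes to 3-hydroxychroman-4-ones, extended here from a ketone to an aldehyde acceptor as in carbene-catalysed acyloin cyclisations of dialdehydes. Ring C closes in the 6-exo-trig mode, with O1–C2 already in place and C3–C4 as the new bond. The new C3 centre is set relative to C2 under thermodynamic control, since C2 can epimerise through the enol of the open aldehyde and C3 through the enediol of the acyloin, so the trans isomer with both substituents equatorial should prevail, and either isomer serves because both centres vanish in step 11. The step needs the ring A formyl group, not the side-chain one, to become the donor, because an enaminol raised at C3 would hold the ring A aryloxide on the neighbouring carbon and could expel it; the more acidic benzylic carbinol C–H of the ring A adduct, the small N-benzyl thiazolylidene that tolerates the two ortho oxygens and the branched carbon beside the side-chain formyl group are expected to direct it so. It also needs acyloin formation to outrun aldol closure to a five-membered ring, which is helped by holding DBU at the precatalyst loading and by the fact that an aldol adduct with fully substituted C2 cannot dehydrate and therefore reverts.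

Step 11
Reactants: 16 trans-3-hydroxy-7-methoxy-5-(methoxymethoxy)-2-[4-methoxy-3-(methoxymethoxy)phenyl]-6,8-bis(3-methylbut-2-enyl)chroman-4-one
Product: 18 3-hydroxy-7-methoxy-5-(methoxymethoxy)-2-[4-methoxy-3-(methoxymethoxy)phenyl]-6,8-bis(3-methylbut-2-enyl)chromen-4-one, via chromane-3,4-dione 17 (not isolated)
Conditions: Dess–Martin periodinane (1.3 equiv), NaHCO3, CH2Cl2, rt
Reagents that add atoms: none
Why: Oxidation of the α-ketol to the 1,2-dione is followed by spontaneous enolisation toward C2, which gives the aromatic 3-hydroxy-4-pyranone and erases both stereocentres; any 4-hydroxychroman-3-one regioisomer or cis isomer carried from step 10 converges on the same dione.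

Step 12
Reactants: 18 3-hydroxy-7-methoxy-5-(methoxymethoxy)-2-[4-methoxy-3-(methoxymethoxy)phenyl]-6,8-bis(3-methylbut-2-enyl)chromen-4-one
Product: 19 3,5-dihydroxy-2-(3-hydroxy-4-methoxyphenyl)-7-methoxy-6,8-bis(3-methylbut-2-enyl)chromen-4-one (CNP0261856.0)
Conditions: 3 M aq. HCl, MeOH, 50 °C
Reagents that add atoms: none
Why: Acid-catalysed acetal exchange with methanol removes both MOM ethers, and the liberated 5-OH is tied up in the hydrogen bond to C4=O, which should restrain it from adding to the neighbouring prenyl alkene under this mild acid.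

**Compound list**

1 | 2,4,6-trihydroxybenzaldehyde | O=Cc1c(O)cc(O)cc1O | starting material
2 | prenyl bromide (1-bromo-3-methylbut-2-ene) | CC(C)=CCBr | starting material
3 | 2,4,6-trihydroxy-3-(3-methylbut-2-enyl)benzaldehyde | O=Cc1c(O)c(CC=C(C)C)c(O)cc1O | intermediate (not isolated)
4 | 2,4,6-trihydroxy-3,5-bis(3-methylbut-2-enyl)benzaldehyde | O=Cc1c(O)c(CC=C(C)C)c(O)c(CC=C(C)C)c1O | intermediate
5 | 2,6-dihydroxy-4-methoxy-3,5-bis(3-methylbut-2-enyl)benzaldehyde | O=Cc1c(O)c(CC=C(C)C)c(OC)c(CC=C(C)C)c1O | intermediate
6 | 2-hydroxy-4-methoxy-6-(methoxymethoxy)-3,5-bis(3-methylbut-2-enyl)benzaldehyde | O=Cc1c(O)c(CC=C(C)C)c(OC)c(CC=C(C)C)c1OCOC | intermediate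
7 | 3-hydroxy-4-methoxyphenylacetic acid | COc1ccc(CC(=O)O)cc1O | starting material
8 | methyl 2-(3-hydroxy-4-methoxyphenyl)acetate | COC(=O)Cc1ccc(OC)c(O)c1 | intermediate
9 | methyl 2-[4-methoxy-3-(methoxymethoxy)phenyl]acetate | COC(=O)Cc1ccc(OC)c(OCOC)c1 | intermediate
10 | lithium enolate of 9 | COC([O-])=Cc1ccc(OC)c(OCOC)c1.[Li+] | intermediate (not isolated)
11 | methyl trimethylsilyl ketene acetal of 9 | COC(O[Si](C)(C)C)=Cc1ccc(OC)c(OCOC)c1 | intermediate (not isolated)
12 | methyl 2-bromo-2-[4-methoxy-3-(methoxymethoxy)phenyl]acetate (racemic) | COC(=O)C(Br)c1ccc(OC)c(OCOC)c1 | intermediate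
13 | methyl 2-[2-formyl-5-methoxy-3-(methoxymethoxy)-4,6-bis(3-methylbut-2-enyl)phenoxy]-2-[4-methoxy-3-(methoxymethoxy)phenyl]acetate (racemic) | COC(=O)C(Oc1c(C=O)c(OCOC)c(CC=C(C)C)c(OC)c1CC=C(C)C)c1ccc(OC)c(OCOC)c1 | intermediate
14 | 2-[2-(hydroxymethyl)-5-methoxy-3-(methoxymethoxy)-4,6-bis(3-methylbut-2-enyl)phenoxy]-2-[4-methoxy-3-(methoxymethoxy)phenyl]ethanol (racemic) | OCC(Oc1c(CO)c(OCOC)c(CC=C(C)C)c(OC)c1CC=C(C)C)c1ccc(OC)c(OCOC)c1 | intermediate
15 | 4-methoxy-2-(methoxymethoxy)-6-{1-[4-methoxy-3-(methoxymethoxy)phenyl]-2-oxoethoxy}-3,5-bis(3-methylbut-2-enyl)benzaldehyde (racemic) | O=Cc1c(OCOC)c(CC=C(C)C)c(OC)c(CC=C(C)C)c1OC(C=O)c1ccc(OC)c(OCOC)c1 | intermediate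
16 | trans-3-hydroxy-7-methoxy-5-(methoxymethoxy)-2-[4-methoxy-3-(methoxymethoxy)phenyl]-6,8-bis(3-methylbut-2-enyl)chroman-4-one (racemic, 2R,3R drawn) | COc1ccc([C@@H]2[C@H](C(=O)c3c(OCOC)c(CC=C(C)C)c(OC)c(CC=C(C)C)c3O2)O)cc1OCOC | intermediate
17 | 7-methoxy-5-(methoxymethoxy)-2-[4-methoxy-3-(methoxymethoxy)phenyl]-6,8-bis(3-methylbut-2-enyl)chromane-3,4-dione (racemic) | COc1ccc(C2Oc3c(CC=C(C)C)c(OC)c(CC=C(C)C)c(OCOC)c3C(=O)C2=O)cc1OCOC | intermediate (not isolated)
18 | 3-hydroxy-7-methoxy-5-(methoxymethoxy)-2-[4-methoxy-3-(methoxymethoxy)phenyl]-6,8-bis(3-methylbut-2-enyl)chromen-4-one | COc1ccc(-c2oc3c(CC=C(C)C)c(OC)c(CC=C(C)C)c(OCOC)c3c(=O)c2O)cc1OCOC | intermediate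
19 | 3,5-dihydroxy-2-(3-hydroxy-4-methoxyphenyl)-7-methoxy-6,8-bis(3-methylbut-2-enyl)chromen-4-one (CNP0261856.0) | COc1ccc(-c2oc3c(CC=C(C)C)c(OC)c(CC=C(C)C)c(O)c3c(=O)c2O)cc1O | target

**Step count**

Total steps: 12. Longest linear sequence: 9 (steps 1–3 and 7–12).

**Steps most likely to fail**

1. Step 10. The carbene may engage the side-chain formyl group first, and the enaminol so formed can expel the ring A aryloxide in an internal redox process. Base-mediated aldol closure to the five-membered ring may also drain the dialdehyde before the acyloin forms. Fallback: set out from 15 and form the C3–C4 bond by reductive instead of polarity-inverted coupling. Intramolecular pinacol coupling with SmI2 in THF at −78 °C, in which the more easily reduced aryl aldehyde gives the ketyl that adds to the side-chain aldehyde, should give 7-methoxy-5-(methoxymethoxy)-2-[4-methoxy-3-(methoxymethoxy)phenyl]-6,8-bis(3-methylbut-2-enyl)chromane-3,4-diol F1 as a mixture of diastereomers. Oxidation of both carbinols with IBX in DMSO at rt, which does not cleave 1,2-diols, passes through dione 17 and comes back to the route at 18.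

2. Step 1. Alkylation may occur at oxygen, stop at the mono-prenyl stage, or go on at an already substituted carbon with loss of aromaticity. Fallback: set out from 1 and install the prenyl groups by cross-coupling. Selective methylation (MeI, K2CO3, acetone) should give 2,6-dihydroxy-4-methoxybenzaldehyde F2. NBS (2 equiv) in MeCN at 0 °C brominates the two free positions to 3,5-dibromo-2,6-dihydroxy-4-methoxybenzaldehyde F3. MOMCl with i-Pr2NEt gives 3,5-dibromo-2-hydroxy-4-methoxy-6-(methoxymethoxy)benzaldehyde F4. Twofold Stille coupling with tributyl(3-methylbut-2-enyl)stannane and Pd(PPh3)4 in DMF at 90 °C comes back to the route at 6.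

3. Step 7. Substitution at the crowded, hydrogen-bonded phenol may be slow, the labile benzylic bromide may decompose first, and base may close the product's ester α-carbon onto the neighbouring formyl group. Fallback: set out from 9 and form the O1–C2 bond by carbenoid insertion without base. Diazo transfer (p-acetamidobenzenesulfonyl azide, DBU, MeCN) should give methyl 2-diazo-2-[4-methoxy-3-(methoxymethoxy)phenyl]acetate F5. Slow addition of F5 to phenol 6 with Rh2(OAc)4 (1 mol%) in CH2Cl2 at rt effects O–H insertion and comes back to the route at 13.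

**Further compounds**

F1 | step 10 | 7-methoxy-5-(methoxymethoxy)-2-[4-methoxy-3-(methoxymethoxy)phenyl]-6,8-bis(3-methylbut-2-enyl)chromane-3,4-diol (mixture of diastereomers) | COc1ccc(C2Oc3c(CC=C(C)C)c(OC)c(CC=C(C)C)c(OCOC)c3C(O)C2O)cc1OCOC
F2 | step 1 | 2,6-dihydroxy-4-methoxybenzaldehyde | O=Cc1c(O)cc(OC)cc1O
F3 | step 1 | 3,5-dibromo-2,6-dihydroxy-4-methoxybenzaldehyde | O=Cc1c(O)c(Br)c(OC)c(Br)c1O
F4 | step 1 | 3,5-dibromo-2-hydroxy-4-methoxy-6-(methoxymethoxy)benzaldehyde | O=Cc1c(O)c(Br)c(OC)c(Br)c1OCOC
F5 | step 7 | methyl 2-diazo-2-[4-methoxy-3-(methoxymethoxy)phenyl]acetate | COC(=O)C(=[N+]=[N-])c1ccc(OC)c(OCOC)c1
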